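**Retrosynthetic overview**

1. The oxane is the only ring that has to be made (both benzene rings are bought) and it is closed in the last step: the O1–C2 bond forms by a cobalt-hydride hydrogen-atom-transfer (radical) hydroalkoxylation of an (E)-styrenyl 1,3-anti triol, which sets C2 with the aryl group equatorial.
2. The C4 carbinol comes from a hydroxyl-directed 1,3-anti reduction of a β-hydroxy enone.
3. The CH2–(4-hydroxyphenyl) bond comes from a nickel-catalysed radical cross-electrophile coupling of a terminal epoxide with 4-bromophenol.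
4. The C6 and C1' stereocentres come from a Sharpless kinetic resolution of the vinyl carbinol made by an acrolein aldol (C5–C6 bond).
5. The aryl–C2 carbon bond comes from a Heck reaction of methyl vinyl ketone with a silyl-protected 4-bromoguaiacol made from catechol.

Assumption: two operations run in one flask without isolating the intermediate count as one step. Acyclic intermediates are numbered along the heptane chain from the guaiacyl end (C1) to the 4-hydroxyphenyl end (C7), so chain C1, C3, C5 and C6 become ring C2, C4, C6 and the side-chain carbinol C1'. TBS = tert-butyldimethylsilyl.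

**Route**

Step 1
Reactants: 1 catechol (benzene-1,2-diol)
Product: 2 guaiacol (2-methoxyphenol)
Conditions: MeI (1.0 equiv), K2CO3 (1.0 equiv), acetone, 56 °C
Reagents that add atoms: iodomethane, CI
Why: Williamson O-methylation of the catechol monoanion, in which one equivalent of MeI keeps the diether low and guaiacol is freed from catechol and veratrole by distillation (no stereocentre).

Step 2
Reactants: 2 guaiacol
Product: 4 (4-bromo-2-methoxyphenoxy)(tert-butyl)dimethylsilane, via 4-bromo-2-methoxyphenol 3 (not isolated)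
Conditions: NBS (1.0 equiv), MeCN, 0 °C; then imidazole (2.5 equiv), TBSCl (1.5 equiv), 23 °C
Reagents that add atoms: N-bromosuccinimide, O=C1CCC(=O)N1Br; tert-butyldimethylsilyl chloride, CC(C)(C)[Si](C)(C)Cl
Why: Electrophilic aromatic bromination goes para to the free hydroxyl (the stronger director), and the phenol is then capped in the same flask as its silyl ether so that the later titanium, acid and oxidant steps never see the electron-rich free guaiacol.

Step 3
Reactants: 4 (4-bromo-2-methoxyphenoxy)(tert-butyl)dimethylsilane; 5 methyl vinyl ketone (but-3-en-2-one)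
Product: 6 (3E)-4-[4-(tert-butyldimethylsilyloxy)-3-methoxyphenyl]but-3-en-2-one
Conditions: Pd(OAc)2 (2 mol%), P(o-tol)3 (5 mol%), Et3N (2 equiv), MeCN, 90 °C
Reagents that add atoms: none
Why: Mizoroki–Heck reaction, in which oxidative addition of the aryl bromide to zerovalent palladium, syn-insertion of the enone and syn-β-hydride elimination give only the (E)-enone.

Step 4
Reactants: 6 (3E)-4-[4-(tert-butyldimethylsilyloxy)-3-methoxyphenyl]but-3-en-2-one; 7 acrolein (prop-2-enal)
Product: 8 racemic (1E)-1-[4-(tert-butyldimethylsilyloxy)-3-methoxyphenyl]-5-hydroxyhepta-1,6-dien-3-one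
Conditions: LiN(iPr)2 (1.1 equiv), THF, −78 °C; acrolein (1.2 equiv), −78 °C; AcOH quench
Reagents that add atoms: none
Why: Kinetic deprotonation of the methyl group gives the cross-conjugated lithium dienolate, which adds 1,2 to acrolein at −78 °C (aldol addition) to give the racemic vinyl carbinol whose C5 centre is sorted out in step 5.

Step 5
Reactants: 8 racemic (1E)-1-[4-(tert-butyldimethylsilyloxy)-3-methoxyphenyl]-5-hydroxyhepta-1,6-dien-3-one
Product: 9 (1E,5S)-1-[4-(tert-butyldimethylsilyloxy)-3-methoxyphenyl]-5-hydroxy-5-[(2R)-oxiran-2-yl]pent-1-en-3-one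
Conditions: Ti(OiPr)4 (15 mol%), L-(+)-diisopropyl tartrate (20 mol%), tBuOOH (0.45 equiv), 4 Å molecular sieves, CH2Cl2, −20 °C
Reagents that add atoms: tert-butyl hydroperoxide, CC(C)(C)OO
Why: Sharpless kinetic resolution, in which the titanium L-(+)-tartrate catalyst epoxidises the (5S) enantiomer of 8 much faster than the (5R) one and with erythro selectivity, so that the (5S)-carbinol and the (2R)-oxirane carbon (later C6 and C1' of the target) are set together in at most 45% yield, while (R)-8 stays behind and the electron-poor enone alkene is not touched.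

Step 6
Reactants: 9 (1E,5S)-1-[4-(tert-butyldimethylsilyloxy)-3-methoxyphenyl]-5-hydroxy-5-[(2R)-oxiran-2-yl]pent-1-en-3-one; 10 4-bromophenol
Product: 11 (1E,5S,6R)-1-[4-(tert-butyldimethylsilyloxy)-3-methoxyphenyl]-5,6-dihydroxy-7-(4-hydroxyphenyl)hept-1-en-3-one
Conditions: NiCl2(dme) (15 mol%), 2,2'-bipyridine (15 mol%), NaI (25 mol%), Et3N·HCl (1.2 equiv), Mn powder (2 equiv), DMPU, 23 °C
Reagents that add atoms: none
Why: Nickel-catalysed reductive cross-electrophile coupling of an epoxide with an aryl bromide (a radical cross-coupling), in which iodide opens the oxirane at CH2, the iodohydrin gives a primary β-hydroxyalkyl radical that is captured by the arylnickel bromide (divalent nickel) and reductive elimination forms the CH2–aryl bond, so neither stereocentre is touched and the buffered medium tolerates the free hydroxyls and the phenol.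

Step 7
Reactants: 11 (1E,5S,6R)-1-[4-(tert-butyldimethylsilyloxy)-3-methoxyphenyl]-5,6-dihydroxy-7-(4-hydroxyphenyl)hept-1-en-3-one
Product: 12 (1E,3S,5S,6R)-1-[4-(tert-butyldimethylsilyloxy)-3-methoxyphenyl]-7-(4-hydroxyphenyl)hept-1-ene-3,5,6-triol
Conditions: Me4NBH(OAc)3 (6 equiv), MeCN/AcOH (1:1), −30 °C
Reagents that add atoms: none
Why: Evans–Saksena reduction, in which the C5 hydroxyl exchanges onto boron and delivers hydride to the ketone intramolecularly through a chair transition state, giving the 1,3-anti diol by 1,2-reduction of the enone (new C3 centre S, the later ring C4 with R descriptor).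

Step 8
Reactants: 12 (1E,3S,5S,6R)-1-[4-(tert-butyldimethylsilyloxy)-3-methoxyphenyl]-7-(4-hydroxyphenyl)hept-1-ene-3,5,6-triol
Product: 14 (2R,4R,6S)-2-(4-hydroxy-3-methoxyphenyl)-6-[(1R)-1-hydroxy-2-(4-hydroxyphenyl)ethyl]oxan-4-ol, via silyl-protected oxane 13 (not isolated)
Conditions: [N,N'-bis(3,5-di-tert-butylsalicylidene)-2,3-dimethylbutane-2,3-diaminato]cobalt, C36H54CoN2O2 (3 mol%), N-fluoro-2,4,6-trimethylpyridinium tetrafluoroborate (1.5 equiv), (Me2SiH)2O (1.5 equiv), PhCF3/acetone (2:1), 0 °C; then KHF2 (3 equiv), MeOH, 23 °C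
Reagents that add atoms: none
Why: Cobalt-hydride hydrogen-atom-transfer hydroalkoxylation (Mukaiyama-type radical hydrofunctionalisation with radical–polar crossover), in which the trivalent cobalt hydride gives H• to C2 of the styrene, the benzylic C1 radical is oxidised at cobalt and trapped by the C5 hydroxyl through a chair with the aryl group, the C3 hydroxyl and the C5 side chain all equatorial (also the thermodynamic isomer of this reversibly ionising p-oxybenzylic ether), which sets ring C2 as R, and KHF2 in MeOH then removes the aryl silyl ether in the same flask.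

**Compound list**

1 | catechol (benzene-1,2-diol) | Oc1ccccc1O | starting material
2 | guaiacol (2-methoxyphenol) | COc1ccccc1O | intermediate
3 | 4-bromo-2-methoxyphenol | COc1cc(Br)ccc1O | intermediate (not isolated)
4 | (4-bromo-2-methoxyphenoxy)(tert-butyl)dimethylsilane | COc1cc(Br)ccc1O[Si](C)(C)C(C)(C)C | intermediate
5 | methyl vinyl ketone (but-3-en-2-one) | CC(=O)C=C | starting material
6 | (3E)-4-[4-(tert-butyldimethylsilyloxy)-3-methoxyphenyl]but-3-en-2-one | CC(=O)/C=C/c1ccc(O[Si](C)(C)C(C)(C)C)c(OC)c1 | intermediate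
7 | acrolein (prop-2-enal) | C=CC=O | starting material
8 | racemic (1E)-1-[4-(tert-butyldimethylsilyloxy)-3-methoxyphenyl]-5-hydroxyhepta-1,6-dien-3-one | C=CC(O)CC(=O)/C=C/c1ccc(O[Si](C)(C)C(C)(C)C)c(OC)c1 | intermediate
9 | (1E,5S)-1-[4-(tert-butyldimethylsilyloxy)-3-methoxyphenyl]-5-hydroxy-5-[(2R)-oxiran-2-yl]pent-1-en-3-one | COc1cc(/C=C/C(=O)C[C@H](O)[C@H]2CO2)ccc1O[Si](C)(C)C(C)(C)C | intermediate
10 | 4-bromophenol | Oc1ccc(Br)cc1 | starting material
11 | (1E,5S,6R)-1-[4-(tert-butyldimethylsilyloxy)-3-methoxyphenyl]-5,6-dihydroxy-7-(4-hydroxyphenyl)hept-1-en-3-one | COc1cc(/C=C/C(=O)C[C@H](O)[C@H](O)Cc2ccc(O)cc2)ccc1O[Si](C)(C)C(C)(C)C | intermediate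
12 | (1E,3S,5S,6R)-1-[4-(tert-butyldimethylsilyloxy)-3-methoxyphenyl]-7-(4-hydroxyphenyl)hept-1-ene-3,5,6-triol | COc1cc(/C=C/[C@@H](O)C[C@H](O)[C@H](O)Cc2ccc(O)cc2)ccc1O[Si](C)(C)C(C)(C)C | intermediate
13 | (2R,4R,6S)-2-[4-(tert-butyldimethylsilyloxy)-3-methoxyphenyl]-6-[(1R)-1-hydroxy-2-(4-hydroxyphenyl)ethyl]oxan-4-ol | COc1cc([C@H]2C[C@@H](O)C[C@@H]([C@H](O)Cc3ccc(O)cc3)O2)ccc1O[Si](C)(C)C(C)(C)C | intermediate (not isolated)
14 | (2R,4R,6S)-2-(4-hydroxy-3-methoxyphenyl)-6-[(1R)-1-hydroxy-2-(4-hydroxyphenyl)ethyl]oxan-4-ol (CNP0116327.2) | COc1cc([C@H]2C[C@@H](O)C[C@@H]([C@H](O)Cc3ccc(O)cc3)O2)ccc1O | target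

**Count**

Total step count: 8.
Longest linear sequence: 8 steps (1 → 2 → 4 → 6 → 8 → 9 → 11 → 12 → 14).

**Steps most likely to fail, with fallbacks**

Step 8 is the largest risk. The cobalt-hydride ring closure is run on a triol that also carries a free phenol. The benzylic cation could be lost by retro-Prins cleavage towards the C3 carbinol or be trapped by the C6 hydroxyl, and the 2,6-cis outcome rests on the chair preference and on equilibration. The fallback closes the ring by a two-electron path and sets out from 11. Catalytic DBU in CH2Cl2 adds the C5 hydroxyl to the enone (oxa-Michael addition, thermodynamic control) and gives the 2,6-cis ketone (2R,6S)-2-[4-(tert-butyldimethylsilyloxy)-3-methoxyphenyl]-6-[(1R)-1-hydroxy-2-(4-hydroxyphenyl)ethyl]oxan-4-one F1. NaBH4 in MeOH at −20 °C attacks F1 from the axial side and gives the equatorial alcohol, which is 13; there the fallback comes back to the route, and KHF2/MeOH as in step 8 gives 14.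

Step 6 is the second risk. The primary radical can add to the enone within the same molecule before it meets nickel, the enone can be reduced by the metal, and the β-hydroxy enone can cyclise early. The fallback puts the aryl group on by a polar epoxide opening after the ketone is gone; it sets out from 9 and comes back at 14. Compound 9 is reduced with Me4NBH(OAc)3 (as in step 7) to the epoxy diol (1E,3S,5S)-1-[4-(tert-butyldimethylsilyloxy)-3-methoxyphenyl]-5-[(2R)-oxiran-2-yl]pent-1-ene-3,5-diol F2. Compound 10 is silylated (TBSCl, imidazole) to tert-butyl(4-bromophenoxy)dimethylsilane F3, which with Mg in THF gives [4-(tert-butyldimethylsilyloxy)phenyl]magnesium bromide F4. Opening of the oxirane of F2 at CH2 with an excess of F4 and CuI (10 mol%) at −30 °C gives (1E,3S,5S,6R)-1-[4-(tert-butyldimethylsilyloxy)-3-methoxyphenyl]-7-[4-(tert-butyldimethylsilyloxy)phenyl]hept-1-ene-3,5,6-triol F5. The conditions of step 8 close the ring to (2R,4R,6S)-2-[4-(tert-butyldimethylsilyloxy)-3-methoxyphenyl]-6-[(1R)-1-hydroxy-2-[4-(tert-butyldimethylsilyloxy)phenyl]ethyl]oxan-4-ol F6, and KHF2/MeOH takes off both silyl groups to give 14.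

Step 5 is the third risk. The titanium alkoxide of the β-hydroxy enone may undergo oxa-Michael or retro-aldol reaction, and the resolution caps the yield below 50%. The fallback takes the C6 and C1' centres from the chiral pool instead; it sets out from 6 and comes back at 9. Bought (S)-glycidol (OC[C@H]1CO1) is oxidised with Dess–Martin periodinane in CH2Cl2 to (2R)-oxirane-2-carbaldehyde F7. The lithium enolate of 6 (LiN(iPr)2, THF, −78 °C) is added to F7. Felkin–Anh addition anti to the oxirane C–O bond gives the erythro adduct 9 as the major diastereomer, and the minor one is removed by chromatography.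

**Further compounds**

F1 | step 8 | (2R,6S)-2-[4-(tert-butyldimethylsilyloxy)-3-methoxyphenyl]-6-[(1R)-1-hydroxy-2-(4-hydroxyphenyl)ethyl]oxan-4-one | COc1cc([C@H]2CC(=O)C[C@@H]([C@H](O)Cc3ccc(O)cc3)O2)ccc1O[Si](C)(C)C(C)(C)C
F2 | step 6 | (1E,3S,5S)-1-[4-(tert-butyldimethylsilyloxy)-3-methoxyphenyl]-5-[(2R)-oxiran-2-yl]pent-1-ene-3,5-diol | COc1cc(/C=C/[C@@H](O)C[C@H](O)[C@H]2CO2)ccc1O[Si](C)(C)C(C)(C)C
F3 | step 6 | tert-butyl(4-bromophenoxy)dimethylsilane | CC(C)(C)[Si](C)(C)Oc1ccc(Br)cc1
F4 | step 6 | [4-(tert-butyldimethylsilyloxy)phenyl]magnesium bromide | CC(C)(C)[Si](C)(C)Oc1ccc([Mg]Br)cc1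
F5 | step 6 | (1E,3S,5S,6R)-1-[4-(tert-butyldimethylsilyloxy)-3-methoxyphenyl]-7-[4-(tert-butyldimethylsilyloxy)phenyl]hept-1-ene-3,5,6-triol | COc1cc(/C=C/[C@@H](O)C[C@H](O)[C@H](O)Cc2ccc(O[Si](C)(C)C(C)(C)C)cc2)ccc1O[Si](C)(C)C(C)(C)C
F6 | step 6 | (2R,4R,6S)-2-[4-(tert-butyldimethylsilyloxy)-3-methoxyphenyl]-6-[(1R)-1-hydroxy-2-[4-(tert-butyldimethylsilyloxy)phenyl]ethyl]oxan-4-ol | COc1cc([C@H]2C[C@@H](O)C[C@@H]([C@H](O)Cc3ccc(O[Si](C)(C)C(C)(C)C)cc3)O2)ccc1O[Si](C)(C)C(C)(C)C
F7 | step 5 | (2R)-oxirane-2-carbaldehyde | O=C[C@H]1CO1
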